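**Retrosynthetic overview**
1. The target is epicatechin gallate-(4β→8)-epigallocatechin gallate-(4β→8)-catechin gallate. The last operations are hydrogenolysis of 22 benzyl ethers, triple galloylation and removal of three silyl ethers.
2. Ring B of the middle unit is attached at C2 by aryllithium addition to a lactone, followed by silane reduction to the 2,3-cis flavan.
3. The strategy rests on C4 of the middle unit: a diaryl methine bonded to C4a of its own ring A and to C8 of the lower catechin, ortho to the ring oxygen O1–C8a and trans to O–C3. It is treated as the adduct of an o-quinone methide with the enamine of a silyloxyacetaldehyde, which forms C3–C4 and then O1–C2 and closes ring C of the middle unit.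
4. The o-hydroxybenzhydrol precursor comes from a salicylaldehyde (epicatechin arylated at C4β with 3,5-dibenzyloxyphenol, then ortho-formylated) and 8-lithiated catechin.
5. Ring order: rings C of the upper and lower units are taken intact from (−)-epicatechin and (+)-catechin; ring C of the middle unit is closed in step 10 and its ring B is added in step 14.

Key step: step 10

Assumption: the enamine of aldehyde 15 is taken to react in the usual E-anti geometry, so the (S)-catalyst is the enantiomer that sets C3 of the middle unit as drawn; 14, 17 and 23 are carried as epimer mixtures at the carbinol, lactol and hemiketal carbon.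

**Route**

Step 1
Reactants: 1 (−)-epicatechin
Product: 2 (−)-epicatechin 5,7,3',4'-tetrabenzyl ether (3-OH free)
Conditions: BnBr (4.4 equiv), K2CO3, DMF, 0 °C → rt
Reagents that add atoms: benzyl bromide, BrCc1ccccc1
Why: Williamson etherification with carbonate base alkylates the four phenols only and leaves the secondary 3-OH and both stereocentres untouched.

Step 2
Reactants: 2 (−)-epicatechin tetrabenzyl ether
Product: 3 4β-(2-ethoxyethoxy) derivative of 2 (C4–O trans to the 3-OH)
Conditions: DDQ (2 equiv), 2-ethoxyethanol, CH2Cl2, rt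
Reagents that add atoms: 2-ethoxyethanol, CCOCCO
Why: DDQ benzylic oxidation removes hydride from C4 to give the ring A-stabilised cation, which the alcohol should capture trans to the 3-OH; this C4 centre is provisional and is reset in step 4.

Step 3
Reactants: 3 4β-(2-ethoxyethoxy)epicatechin tetrabenzyl ether
Product: 4 3-O-TBS ether of 3
Conditions: TBSCl, imidazole, DMAP (cat.), DMF, rt → 40 °C
Reagents that add atoms: tert-butyldimethylsilyl chloride, CC(C)(C)[Si](C)(C)Cl
Why: base-mediated silylation of the only hydroxyl avoids any Lewis acid that could ionise the C4 acetal.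

Step 4
Reactants: 4 3-O-TBS-4β-(2-ethoxyethoxy)epicatechin tetrabenzyl ether; 5 3,5-bis(benzyloxy)phenol (4 equiv)
Product: 6 3,5-bis(benzyloxy)-2-(3-O-TBS-tetra-O-benzylepicatechin-4β-yl)phenol
Conditions: TMSOTf (0.3 equiv), CH2Cl2, −78 → −40 °C
Reagents that add atoms: none
Why: Friedel–Crafts arylation of the C4 cation released by TMSOTf; the nucleophile should attack trans to the pseudo-axial 3-OTBS group (4β, 3,4-trans, as is general for 2,3-cis flavan-4-yl cations) and through the carbon ortho to its free OH, which is flanked by OH and OBn and is less hindered than the carbon between two OBn groups (the same bias that directs benzylated catechins to C8), while excess 5 suppresses double alkylation.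

Step 5
Reactants: 6 phenol carrying the upper flavan
Product: 7 4,6-bis(benzyloxy)-2-hydroxy-3-(3-O-TBS-tetra-O-benzylepicatechin-4β-yl)benzaldehyde
Conditions: MgCl2, Et3N, (CH2O)n, MeCN, reflux
Reagents that add atoms: paraformaldehyde (as formaldehyde), C=O
Why: magnesium phenolate-directed ortho-formylation (Casnati–Skattebøl) delivers the formyl group only ortho to a free phenol, and the single open ortho carbon is the future C4a of the middle unit.

Step 6
Reactants: 8 (+)-catechin
Product: 9 (+)-catechin 5,7,3',4'-tetrabenzyl ether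
Conditions: BnBr (4.4 equiv), K2CO3, DMF, 0 °C → rt
Reagents that add atoms: benzyl bromide, BrCc1ccccc1
Why: Williamson etherification of the four phenols as in step 1.

Step 7
Reactants: 9 (+)-catechin tetrabenzyl ether
Product: 10 8-bromocatechin tetrabenzyl ether
Conditions: NBS (1.0 equiv), CH2Cl2, −78 °C → rt
Reagents that add atoms: N-bromosuccinimide, O=C1CCC(=O)N1Br
Why: electrophilic aromatic bromination of the phloroglucinol-type ring A, which in benzylated flavan-3-ols occurs at C8 (next to the ring oxygen) in preference to the more hindered C6.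

Step 8
Reactants: 10 8-bromocatechin tetrabenzyl ether
Product: 11 8-bromo-3-O-TBS-catechin tetrabenzyl ether
Conditions: TBSCl, imidazole, DMF, rt
Reagents that add atoms: tert-butyldimethylsilyl chloride, CC(C)(C)[Si](C)(C)Cl
Why: standard silylation of the 3-OH, which removes the only acidic proton before lithiation.

Step 9
Reactants: 7 salicylaldehyde carrying the upper flavan; 11 8-bromo-3-O-TBS-catechin tetrabenzyl ether (1.5 equiv)
Product: 14 o-hydroxybenzhydrol joining C4a of the middle ring A to C8 of the lower unit (both carbinol epimers), via sodium phenolate 12 (not isolated), via aryllithium 13 (not isolated)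
Conditions: 7: NaH (1.05 equiv), THF, 0 °C; 11: n-BuLi, THF, −78 °C; phenolate solution added, −78 → −20 °C; pH 7 buffer; Et3N-deactivated silica
Reagents that add atoms: none
Why: Li–Br exchange gives the C8 aryllithium, which undergoes 1,2-addition to the aldehyde of the pre-formed phenolate (the usual entry to o-hydroxybenzhydrols from salicylaldehydes); the carbinol centre forms unselectively, which does no harm because it becomes sp2 in step 10.

Step 10
Reactants: 14 o-hydroxybenzhydrol; 15 (tert-butyldimethylsilyloxy)acetaldehyde (4 equiv)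
Product: 17 trimer with the middle unit as its 3-O-TBS-chroman-2-ol (3,4-trans; both anomers at C2), via o-quinone methide 16 (not isolated)
Conditions: (S)-α,α-diphenylprolinol trimethylsilyl ether (20 mol %), PhCO2H (20 mol %), slow addition of 15, CH2Cl2, 0 °C → rt
Reagents that add atoms: none
Why: PhCO2H dehydrates 14 reversibly to o-quinone methide 16, whose methide carbon (the future C4) already carries C8 of the lower unit, while the amine turns 15 into its enamine, and the enamine α-carbon adds to the methide carbon (Michael-type, C3–C4) with re-aromatisation of ring A. Hydrolysis of the iminium ion returns the catalyst and the freed C8a phenol closes ring C on the aldehyde as the lactol (O1–C2, 6-exo-trig hemiacetalisation), so the whole is a formal [4+2] annulation in which one molecule of water is lost from 14. The closest known reaction type is the diarylprolinol silyl ether-catalysed [4+2] annulation of aldehydes with o-quinone methides generated from o-hydroxybenzhydrols, which gives trans-3,4-disubstituted chroman-2-ols. C3 is set by the catalyst, whose CPh2OTMS group shields one enamine face so that the (S)-enantiomer should give the 3α-oxygen of the target; C4 follows from the synclinal (syn-Michael) approach that leads to the 3,4-trans ring, which is also the more stable arrangement should the addition be reversible, and C2 stays an anomeric mixture because it is oxidised in step 11. The step needs a single mode of ring closure and catalyst control beside two resident chiral units: only the C8a oxygen of ring A is free (O5 and O7 are benzyl ethers), and the reacting carbons lie several bonds from the stereocentres of the flanking flavans, so the catalyst's shielding is expected to dominate. The weak acid should leave the three silyl ethers and the acid-sensitive C4–C8 bond to the upper unit intact.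

Step 11
Reactants: 17 lactol
Product: 18 trimer with the middle unit as its 3-O-TBS-4-aryl-3,4-dihydrocoumarin (lactone)
Conditions: n-Pr4N[RuO4] (5 mol %), NMO, 4 Å MS, CH2Cl2, rt
Reagents that add atoms: none
Why: perruthenate-catalysed (Ley) oxidation converts both lactol anomers into one lactone under neutral conditions that do not epimerise C3 or touch benzyl and silyl ethers.

Step 12
Reactants: 19 5-bromo-1,2,3-trimethoxybenzene
Product: 20 5-bromobenzene-1,2,3-triol
Conditions: BBr3 (3.5 equiv), CH2Cl2, −78 °C → rt; H2O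
Reagents that add atoms: none
Why: BBr3 cleavage of aryl methyl ethers; the aryl bromide is inert.

Step 13
Reactants: 20 5-bromobenzene-1,2,3-triol
Product: 21 5-bromo-1,2,3-tris(benzyloxy)benzene
Conditions: BnBr (3.5 equiv), K2CO3, DMF, rt, N2
Reagents that add atoms: benzyl bromide, BrCc1ccccc1
Why: Williamson etherification of the three phenols gives the benzyl-protected ring B precursor.

Step 14
Reactants: 18 lactone; 21 5-bromo-1,2,3-tris(benzyloxy)benzene (1.3 equiv)
Product: 23 trimer with the middle unit as its 2-(3,4,5-tribenzyloxyphenyl)chroman-2-ol (hemiketal in equilibrium with the ring-opened hydroxy ketone), via aryllithium 22 (not isolated)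
Conditions: 21: n-BuLi, THF, −78 °C; then 18, −78 °C; pH 7 buffer at −78 °C
Reagents that add atoms: none
Why: single addition of an aryllithium to an α-oxygenated lactone at low temperature (the lactone-to-lactol stage of C-aryl glycoside synthesis) forms the C2–aryl bond, and the crowded tetrahedral intermediate or its hindered ketone should resist a second addition; the C2 centre is not controlled here and is set in step 15.

Step 15
Reactants: 23 hemiketal
Product: 25 tris-TBS perbenzylated trimer with the middle unit as the 2,3-cis-3,4-trans flavan, via oxocarbenium ion 24 (not isolated)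
Conditions: Et3SiH (5 equiv), BF3·OEt2 (1.5 equiv), CH2Cl2, −78 → −40 °C
Reagents that add atoms: none
Why: ionic hydrogenation of the hemiketal (silane reduction of a 2-aryl oxocarbenium ion, as in C-aryl glycoside and 2,3-cis-flavan reductive etherification); the 3-OTBS group should sit pseudo-axial to avoid allylic strain with the coplanar ring B and hydride should enter anti to it, placing ring B cis to O–C3.

Step 16
Reactants: 25 tris-TBS trimer
Product: 26 perbenzylated trimer with three free 3-hydroxyls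
Conditions: TBAF (6 equiv), AcOH (6 equiv), THF, rt → 40 °C
Reagents that add atoms: none
Why: fluoride cleavage of the three secondary silyl ethers; acetic acid buffering keeps the medium from becoming basic, and benzyl ethers are inert.

Step 17
Reactants: 26 triol; 27 3,4,5-tris(benzyloxy)benzoic acid (6 equiv used; three molecules are incorporated, one at each 3-hydroxyl)
Product: 28 perbenzylated tri-O-gallate (22 benzyl ethers)
Conditions: 27 (6 equiv), DCC, DMAP, CH2Cl2, rt → 40 °C
Reagents that add atoms: 3,4,5-tris(benzyloxy)benzoic acid (second and third molecule of 27), OC(=O)c1cc(OCc9ccccc9)c(OCc9ccccc9)c(OCc9ccccc9)c1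
Why: Steglich esterification acylates each of the three hindered secondary alcohols with one molecule of acid 27 through the acylpyridinium ion, so three tribenzylgalloyl groups are installed in one operation without affecting any stereocentre.

Step 18
Reactants: 28 perbenzylated tri-O-gallate
Product: 29 CNP0321910.1 (target)
Conditions: H2 (1 atm), Pd(OH)2/C, THF/MeOH/H2O, rt
Reagents that add atoms: none
Why: catalytic hydrogenolysis removes all 22 benzyl ethers; gallate esters and the C2 and C4 aryl-bearing stereocentres are stable under neutral conditions at room temperature.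

**Compound list**

1 | (−)-epicatechin | Oc1cc(O)c2c(c1)O[C@H](c1ccc(O)c(O)c1)[C@H](O)C2 | starting material
2 | (−)-epicatechin 5,7,3',4'-tetrabenzyl ether | c9ccccc9COc1cc(OCc9ccccc9)c2c(c1)O[C@H](c1ccc(OCc9ccccc9)c(OCc9ccccc9)c1)[C@H](O)C2 | intermediate
3 | 4β-(2-ethoxyethoxy)epicatechin tetrabenzyl ether | c9ccccc9COc1cc(OCc9ccccc9)c2c(c1)O[C@H](c1ccc(OCc9ccccc9)c(OCc9ccccc9)c1)[C@H](O)[C@H]2OCCOCC | intermediate
4 | 3-O-TBS ether of 3 | c9ccccc9COc1cc(OCc9ccccc9)c2c(c1)O[C@H](c1ccc(OCc9ccccc9)c(OCc9ccccc9)c1)[C@H](O[Si](C)(C)C(C)(C)C)[C@H]2OCCOCC | intermediate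
5 | 3,5-bis(benzyloxy)phenol | Oc1cc(OCc9ccccc9)cc(OCc9ccccc9)c1 | starting material
6 | 3,5-bis(benzyloxy)-2-(3-O-TBS-tetra-O-benzylepicatechin-4β-yl)phenol | Oc1cc(OCc9ccccc9)cc(OCc9ccccc9)c1[C@H]6c7c(OCc9ccccc9)cc(OCc9ccccc9)cc7O[C@H](c8ccc(OCc9ccccc9)c(OCc9ccccc9)c8)[C@@H]6O[Si](C)(C)C(C)(C)C | intermediate
7 | 4,6-bis(benzyloxy)-2-hydroxy-3-(3-O-TBS-tetra-O-benzylepicatechin-4β-yl)benzaldehyde | O=Cc2c(OCc9ccccc9)cc(OCc9ccccc9)c([C@H]6c7c(OCc9ccccc9)cc(OCc9ccccc9)cc7O[C@H](c8ccc(OCc9ccccc9)c(OCc9ccccc9)c8)[C@@H]6O[Si](C)(C)C(C)(C)C)c2O | intermediate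
8 | (+)-catechin | Oc1cc(O)c2c(c1)O[C@H](c1ccc(O)c(O)c1)[C@@H](O)C2 | starting material
9 | (+)-catechin 5,7,3',4'-tetrabenzyl ether | c9ccccc9COc1cc(OCc9ccccc9)c2c(c1)O[C@H](c1ccc(OCc9ccccc9)c(OCc9ccccc9)c1)[C@@H](O)C2 | intermediate
10 | 8-bromocatechin tetrabenzyl ether | Brc3c(OCc9ccccc9)cc(OCc9ccccc9)c4c3O[C@H](c5ccc(OCc9ccccc9)c(OCc9ccccc9)c5)[C@@H](O)C4 | intermediate
11 | 8-bromo-3-O-TBS-catechin tetrabenzyl ether | Brc3c(OCc9ccccc9)cc(OCc9ccccc9)c4c3O[C@H](c5ccc(OCc9ccccc9)c(OCc9ccccc9)c5)[C@@H](O[Si](C)(C)C(C)(C)C)C4 | intermediate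
12 | sodium phenolate of 7 | O=Cc2c(OCc9ccccc9)cc(OCc9ccccc9)c([C@H]6c7c(OCc9ccccc9)cc(OCc9ccccc9)cc7O[C@H](c8ccc(OCc9ccccc9)c(OCc9ccccc9)c8)[C@@H]6O[Si](C)(C)C(C)(C)C)c2[O-].[Na+] | intermediate
13 | 8-lithio-3-O-TBS-catechin tetrabenzyl ether | [Li]c3c(OCc9ccccc9)cc(OCc9ccccc9)c4c3O[C@H](c5ccc(OCc9ccccc9)c(OCc9ccccc9)c5)[C@@H](O[Si](C)(C)C(C)(C)C)C4 | intermediate
14 | o-hydroxybenzhydrol (either carbinol epimer) | OC(c3c(OCc9ccccc9)cc(OCc9ccccc9)c4c3O[C@H](c5ccc(OCc9ccccc9)c(OCc9ccccc9)c5)[C@@H](O[Si](C)(C)C(C)(C)C)C4)c2c(OCc9ccccc9)cc(OCc9ccccc9)c([C@H]6c7c(OCc9ccccc9)cc(OCc9ccccc9)cc7O[C@H](c8ccc(OCc9ccccc9)c(OCc9ccccc9)c8)[C@@H]6O[Si](C)(C)C(C)(C)C)c2O | intermediate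
15 | (tert-butyldimethylsilyloxy)acetaldehyde | O=CCO[Si](C)(C)C(C)(C)C | starting material
16 | o-quinone methide from 14 | O=C1C(=Cc3c(OCc9ccccc9)cc(OCc9ccccc9)c4c3O[C@H](c5ccc(OCc9ccccc9)c(OCc9ccccc9)c5)[C@@H](O[Si](C)(C)C(C)(C)C)C4)C(OCc9ccccc9)=CC(OCc9ccccc9)=C1[C@H]6c7c(OCc9ccccc9)cc(OCc9ccccc9)cc7O[C@H](c8ccc(OCc9ccccc9)c(OCc9ccccc9)c8)[C@@H]6O[Si](C)(C)C(C)(C)C | intermediate
17 | trimer with middle unit as 3-O-TBS-chroman-2-ol (lactol, both anomers) | CC(C)(C)[Si](C)(C)O[C@@H]1[C@@H](c3c(OCc9ccccc9)cc(OCc9ccccc9)c4c3O[C@H](c5ccc(OCc9ccccc9)c(OCc9ccccc9)c5)[C@@H](O[Si](C)(C)C(C)(C)C)C4)c2c(OCc9ccccc9)cc(OCc9ccccc9)c([C@H]6c7c(OCc9ccccc9)cc(OCc9ccccc9)cc7O[C@H](c8ccc(OCc9ccccc9)c(OCc9ccccc9)c8)[C@@H]6O[Si](C)(C)C(C)(C)C)c2OC1O | intermediate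
18 | trimer with middle unit as 3-O-TBS-3,4-dihydrocoumarin (lactone) | CC(C)(C)[Si](C)(C)O[C@@H]1[C@@H](c3c(OCc9ccccc9)cc(OCc9ccccc9)c4c3O[C@H](c5ccc(OCc9ccccc9)c(OCc9ccccc9)c5)[C@@H](O[Si](C)(C)C(C)(C)C)C4)c2c(OCc9ccccc9)cc(OCc9ccccc9)c([C@H]6c7c(OCc9ccccc9)cc(OCc9ccccc9)cc7O[C@H](c8ccc(OCc9ccccc9)c(OCc9ccccc9)c8)[C@@H]6O[Si](C)(C)C(C)(C)C)c2OC1=O | intermediate
19 | 5-bromo-1,2,3-trimethoxybenzene | COc1cc(Br)cc(OC)c1OC | starting material
20 | 5-bromobenzene-1,2,3-triol | Oc1cc(Br)cc(O)c1O | intermediate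
21 | 5-bromo-1,2,3-tris(benzyloxy)benzene | Brc1cc(OCc9ccccc9)c(OCc9ccccc9)c(OCc9ccccc9)c1 | intermediate
22 | 3,4,5-tris(benzyloxy)phenyllithium | [Li]c1cc(OCc9ccccc9)c(OCc9ccccc9)c(OCc9ccccc9)c1 | intermediate
23 | trimer with middle unit as 2-aryl-chroman-2-ol (hemiketal, C2 epimers) | CC(C)(C)[Si](C)(C)O[C@@H]1[C@@H](c3c(OCc9ccccc9)cc(OCc9ccccc9)c4c3O[C@H](c5ccc(OCc9ccccc9)c(OCc9ccccc9)c5)[C@@H](O[Si](C)(C)C(C)(C)C)C4)c2c(OCc9ccccc9)cc(OCc9ccccc9)c([C@H]6c7c(OCc9ccccc9)cc(OCc9ccccc9)cc7O[C@H](c8ccc(OCc9ccccc9)c(OCc9ccccc9)c8)[C@@H]6O[Si](C)(C)C(C)(C)C)c2OC1(O)c5cc(OCc9ccccc9)c(OCc9ccccc9)c(OCc9ccccc9)c5 | intermediate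
24 | 2-aryl oxocarbenium ion from 23 | CC(C)(C)[Si](C)(C)O[C@@H]1[C@@H](c3c(OCc9ccccc9)cc(OCc9ccccc9)c4c3O[C@H](c5ccc(OCc9ccccc9)c(OCc9ccccc9)c5)[C@@H](O[Si](C)(C)C(C)(C)C)C4)c2c(OCc9ccccc9)cc(OCc9ccccc9)c([C@H]6c7c(OCc9ccccc9)cc(OCc9ccccc9)cc7O[C@H](c8ccc(OCc9ccccc9)c(OCc9ccccc9)c8)[C@@H]6O[Si](C)(C)C(C)(C)C)c2[O+]=C1c5cc(OCc9ccccc9)c(OCc9ccccc9)c(OCc9ccccc9)c5 | intermediate
25 | tris-TBS perbenzylated trimer (middle unit 2,3-cis-3,4-trans) | CC(C)(C)[Si](C)(C)O[C@@H]1[C@@H](c3c(OCc9ccccc9)cc(OCc9ccccc9)c4c3O[C@H](c5ccc(OCc9ccccc9)c(OCc9ccccc9)c5)[C@@H](O[Si](C)(C)C(C)(C)C)C4)c2c(OCc9ccccc9)cc(OCc9ccccc9)c([C@H]6c7c(OCc9ccccc9)cc(OCc9ccccc9)cc7O[C@H](c8ccc(OCc9ccccc9)c(OCc9ccccc9)c8)[C@@H]6O[Si](C)(C)C(C)(C)C)c2O[C@@H]1c5cc(OCc9ccccc9)c(OCc9ccccc9)c(OCc9ccccc9)c5 | intermediate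
26 | perbenzylated trimer triol | O[C@@H]1[C@@H](c3c(OCc9ccccc9)cc(OCc9ccccc9)c4c3O[C@H](c5ccc(OCc9ccccc9)c(OCc9ccccc9)c5)[C@@H](O)C4)c2c(OCc9ccccc9)cc(OCc9ccccc9)c([C@H]6c7c(OCc9ccccc9)cc(OCc9ccccc9)cc7O[C@H](c8ccc(OCc9ccccc9)c(OCc9ccccc9)c8)[C@@H]6O)c2O[C@@H]1c5cc(OCc9ccccc9)c(OCc9ccccc9)c(OCc9ccccc9)c5 | intermediate
27 | 3,4,5-tris(benzyloxy)benzoic acid | OC(=O)c1cc(OCc9ccccc9)c(OCc9ccccc9)c(OCc9ccccc9)c1 | starting material
28 | perbenzylated tri-O-gallate | O=C(O[C@@H]1[C@@H](c3c(OCc9ccccc9)cc(OCc9ccccc9)c4c3O[C@H](c5ccc(OCc9ccccc9)c(OCc9ccccc9)c5)[C@@H](OC(=O)c5cc(OCc9ccccc9)c(OCc9ccccc9)c(OCc9ccccc9)c5)C4)c2c(OCc9ccccc9)cc(OCc9ccccc9)c([C@H]6c7c(OCc9ccccc9)cc(OCc9ccccc9)cc7O[C@H](c8ccc(OCc9ccccc9)c(OCc9ccccc9)c8)[C@@H]6OC(=O)c8cc(OCc9ccccc9)c(OCc9ccccc9)c(OCc9ccccc9)c8)c2O[C@@H]1c5cc(OCc9ccccc9)c(OCc9ccccc9)c(OCc9ccccc9)c5)c5cc(OCc9ccccc9)c(OCc9ccccc9)c(OCc9ccccc9)c5 | intermediate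
29 | CNP0321910.1 | O=C(O[C@@H]1[C@@H](c2c(O)cc(O)c3c2O[C@H](c2ccc(O)c(O)c2)[C@@H](OC(=O)c2cc(O)c(O)c(O)c2)C3)c2c(O)cc(O)c([C@H]3c4c(O)cc(O)cc4O[C@H](c4ccc(O)c(O)c4)[C@@H]3OC(=O)c3cc(O)c(O)c(O)c3)c2O[C@@H]1c1cc(O)c(O)c(O)c1)c1cc(O)c(O)c(O)c1 | target

**Step count and risks**

Total step count: 18. Longest linear sequence: 13 steps (1–5, 9–11, 14–18, from (−)-epicatechin).

Steps most likely to fail:

1. Step 10. The quinone methide is strongly stabilised and its methide carbon is flanked by four ortho substituents, so C–C bond formation may be slow and lose out to self-aldolisation of 15. Facial selectivity may also be poor if the catalyst and the two resident flavan units are mismatched. The fallback sets out from benzhydrol 14 and returns at lactone 18. (S)-4-Benzyl-3-[(tert-butyldimethylsilyloxy)acetyl]oxazolidin-2-one F1 is made by N-acylation of (S)-4-benzyloxazolidin-2-one with the pivalic mixed anhydride of (tert-butyldimethylsilyloxy)acetic acid. F1 is enolised with TiCl4 and i-Pr2NEt in CH2Cl2 at −78 °C and 14 is added. The Lewis acid ionises the carbinol and the chelated Z-enolate should capture the diarylmethyl cation on the face away from the benzyl group (auxiliary-controlled SN1-type alkylation of a titanium enolate), giving imide adduct F2 with C3 as required. With Et3N and DMAP the phenol acylates itself on the imide carbonyl, releasing the auxiliary, and 18 is obtained after separation from its C4 epimer.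

2. Step 15. Facial selectivity of hydride delivery may be poor, because the face anti to the 3-OTBS group is also the face of the pseudo-axial C4 aryl group. The Lewis acid may also cleave a silyl ether or the acid-sensitive interflavan bonds. The fallback sets out from lactol 17 and returns at 25, bypassing steps 11, 14 and 15. Lactol 17 is treated with aryllithium 22 (2.5 equiv, THF, −78 °C); the first equivalent opens the lactol to the phenolate aldehyde and the second adds to the α-silyloxy aldehyde with the polar Felkin–Anh preference, giving anti carbinol F3 (C2–OH anti to C3–OTBS). Mitsunobu cyclisation (PPh3, DIAD, toluene, 0 °C) then lets the phenol displace the activated benzylic hydroxyl with inversion, closing ring C as the 2,3-cis flavan 25.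

3. Step 9. Addition of the di-ortho-substituted aryllithium to the electron-rich, di-ortho-substituted phenolate aldehyde may be sluggish, so the aryllithium may be lost to protonation, and the product may ionise on work-up. The fallback reverses the polarity; it sets out from phenol 6 and bromide 11 and returns at 14, bypassing step 5. Bromide 11 is lithiated as in step 9 and aryllithium 13 is quenched with DMF to give 8-formyl-3-O-TBS-catechin tetrabenzyl ether F4. Phenol 6 is treated with EtMgBr in toluene and F4 is added; the magnesium phenolate should deliver the aldehyde to its only free ortho carbon through a six-membered chelate (ortho-specific hydroxyalkylation of magnesium phenolates), giving 14.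

**Further compounds**

F1 | step 10 | (S)-4-benzyl-3-[(tert-butyldimethylsilyloxy)acetyl]oxazolidin-2-one | CC(C)(C)[Si](C)(C)OCC(=O)N1[C@@H](Cc2ccccc2)COC1=O
F2 | step 10 | N-acyloxazolidinone adduct of the diarylmethyl cation (ring C open, phenol free) | CC(C)(C)[Si](C)(C)O[C@H]([C@@H](c3c(OCc9ccccc9)cc(OCc9ccccc9)c4c3O[C@H](c5ccc(OCc9ccccc9)c(OCc9ccccc9)c5)[C@@H](O[Si](C)(C)C(C)(C)C)C4)c2c(OCc9ccccc9)cc(OCc9ccccc9)c([C@H]6c7c(OCc9ccccc9)cc(OCc9ccccc9)cc7O[C@H](c8ccc(OCc9ccccc9)c(OCc9ccccc9)c8)[C@@H]6O[Si](C)(C)C(C)(C)C)c2O)C(=O)N1[C@@H](Cc5ccccc5)COC1=O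
F3 | step 15 | anti carbinol from aryllithium addition to the open form of 17 (ring C open, phenol free) | CC(C)(C)[Si](C)(C)O[C@H]([C@@H](c3c(OCc9ccccc9)cc(OCc9ccccc9)c4c3O[C@H](c5ccc(OCc9ccccc9)c(OCc9ccccc9)c5)[C@@H](O[Si](C)(C)C(C)(C)C)C4)c2c(OCc9ccccc9)cc(OCc9ccccc9)c([C@H]6c7c(OCc9ccccc9)cc(OCc9ccccc9)cc7O[C@H](c8ccc(OCc9ccccc9)c(OCc9ccccc9)c8)[C@@H]6O[Si](C)(C)C(C)(C)C)c2O)[C@@H](O)c5cc(OCc9ccccc9)c(OCc9ccccc9)c(OCc9ccccc9)c5
F4 | step 9 | 8-formyl-3-O-TBS-catechin tetrabenzyl ether | O=Cc3c(OCc9ccccc9)cc(OCc9ccccc9)c4c3O[C@H](c5ccc(OCc9ccccc9)c(OCc9ccccc9)c5)[C@@H](O[Si](C)(C)C(C)(C)C)C4
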